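The earlier runs and the new flask were computed with constants of no real substance; scatter was added.

The amounts come first: every flask holds c(coupling partner) = 1.12 M against 0.28 M of substrate, the limiting reagent, and a catalyst charge of 140 µM.

| setting | amber | eta | beta | epsilon | alpha |
|---|---|---|---|---|---|
| substrate | 0.28 M | 0.28 M | 0.28 M | 0.28 M | 0.28 M |
| coupling partner | 4 equiv | 4.00 equiv | 4.00 equiv | 4.00 equiv | 4.00 equiv |
| free catalyst | 0.05 mol% | 0.05 mol% | 0.05 mol% | 0.05 mol% | 0.05 mol% |
| added ligand | 180 µM | 89 µM | 89 µM | 89 µM | 89 µM |
| temperature | 10 °C |  | 10 °C | −5 °C | 25 °C |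
| remark | run made earlier | at −5 °C until 80 s, from then on at 25 °C |  |  |  |
| time |  | 4.0 min | 4.0 min | 4.0 min | 4.0 min |

amber run (percent of the substrate charged)

| time / s | target / % |
|---|---|
| 10.0 | 1.9 |
| 15.0 | 3.4 |
| 25.0 | 7.3 |
| 40.0 | 7.5 |
| 80.0 | 16.3 |

(each reading ± 1 percentage point)

- the earlier runs were read with a standard deviation of 1 percentage point
- the earlier runs do not show what temperature does; that part of a forecast is a guess
- no earlier run changes the charge of added ligand; that part of a forecast is a guess

* the flask that comes out highest in amount of target, in percent of the substrate charged, or "all alike" when all lie within 1.5 percentage points (eta / beta / epsilon / alpha / all alike)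
* target at the end, in percent of the substrate charged, eta
* target at the end, in percent of the substrate charged, beta
* target at the end, in percent of the substrate charged, epsilon
* target at the end, in percent of the substrate charged, alpha

The amber run gives one usable quantity. Its last reading, 16.3 % at 80.0 s, gives the clearing time, the time in which the charged substrate would be used up if the amber slope held: 491 s. This is a reading and carries the scatter of 1 percentage point.

The reckoning here builds the flask on it step by step. With the main step as a straight line, beta loses 48.9 % of its substrate in 4.0 min. If the rate instead follows c(substrate), the loss is 1 − exp(−t/τ), which gives 38.7 %, so the number drops by 10 points.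

The rest is guesswork. The added ligand stands above the catalyst charge in amber, 180 µM, and below it in beta, 89 µM, but no earlier run moves it, so this reckoning keeps the clearing time as a guess. For temperature, a guessed factor of 3 between 10 °C and 25 °C, and again between −5 °C and 10 °C, gives a clearing time of 164 s when hot and 1473 s when cold. Substrate lost is then 76.9 % in alpha, 15.0 % in epsilon and 64.4 % in eta, whose switch comes at 80 s. This reckoning reads these figures as target, which holds so long as nothing consumes target.

The forecast also ranks alpha highest, with numbers of its own: 63 % in eta, 38 % in beta, 11 % in epsilon and 74 % in alpha. On the ligand it says: “The direction of that effect is unknown, so I keep the rate about the same and widen the ranges.”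

The flasks give 29.2 % in eta, 33.0 % in beta, 16.0 % in epsilon and 20.1 % in alpha, so beta stands highest.

    free catalyst + added ligand ⇌ idle complex, settled at all times (K = 1.00 × 10⁵ M⁻¹, ΔH = 17.0 kJ mol⁻¹)
    catalyst intermediate C ⇌ free catalyst + target (K = 0.160 M, k = 178 s⁻¹, Ea = 65.0 kJ mol⁻¹, ΔH = −22.0 kJ mol⁻¹)
    substrate + free catalyst → catalyst intermediate A (k = 893 M⁻¹ s⁻¹, Ea = 38.0 kJ mol⁻¹)
    coupling partner + catalyst intermediate A ⇌ catalyst intermediate B (K = 1.74 M⁻¹, k = 228 M⁻¹ s⁻¹, Ea = 38.0 kJ mol⁻¹, ΔH = −68.0 kJ mol⁻¹)
    catalyst intermediate B → catalyst intermediate C (k = 45.0 s⁻¹, Ea = 61.0 kJ mol⁻¹)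
    coupling partner + target → over-reaction product (k = 0.0165 M⁻¹ s⁻¹, Ea = 48.0 kJ mol⁻¹)
    (constants at 25 °C)

Beta has lost 62.1 % of its substrate, against 48.9 % on the straight line of the clearing time, and that loss divides into 33.0 % target and 29.1 % over-reaction product. Alpha at 4.00 min has lost 98.7 % of its substrate, against 76.9 % reckoned on a clearing time of 164 s, and holds 20.1 % target beside 78.6 % over-reaction product, while target facing the coupling partner left in alpha has a lifetime against over-reaction, 1/(k·c(coupling partner)), of 97.2 s, shorter than the 4.0 min of the run.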